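We take a small charge of catalyst, send it round the cycle below, and ask how much target stands at the end of the run.

in all of them: substrate 0.017 M; reagent 0.0850 M; time 2.5 d
- ash: free catalyst 8.0 µM
- cedar: free catalyst 25 µM
- larch: free catalyst 80 µM
- oak: free catalyst 250 µM

    reagent + free catalyst → catalyst intermediate A (k1 = 416 /M/h)
    substrate + catalyst intermediate A → catalyst intermediate B (k2 = 27100 /M/h)
    catalyst intermediate C → free catalyst + target (k3 = 46.7 /h)
    catalyst intermediate B → by-product + catalyst intermediate C (k4 = 34.4 /h)
    target ⇌ isomer of the product (K5 = 30, k5 = 0.0426 /h)

- "hardly changes" means that all values lie within two and a half points (for a concentration: within two and a half percent of the largest)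
- run time (ash): 2.5 d

- amount of target at the end, in percent of the substrate charged for ash, cedar, larch, oak, in this order
- how the row runs (falls, then rises / rises, then falls / rises all the way / falls all the way / hardly changes)

We climb a ladder of times from the fastest, and the rungs above it change places from flask to flask. One lap of the cycle adds four mean waits, taken at the charged concentrations:

lap = 7.81 s (catalyst intermediate A meets substrate) + 77.1 s (catalyst intermediate C breaks up) + 102 s (free catalyst meets reagent) + 105 s (catalyst intermediate B breaks up) = 291 s

There is no single rate-limiting step: the longest wait, 105 s, is a third of the lap.

The next rung is the substrate charge over the catalyst charge, times the lap. This is the clearing time 172 h, given here for ash. We replace the curve of target formation by its mean, a steady rate over the clearing time, so target is born on average at half that time.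

Against this moving rung stands one that contains no catalyst charge: target and the isomer of the product relax together at 0.0440 /h, the forward and back constants added. Their half-life of 0.656 d is short against the run of 60 h, and the floor is 3.23 % target. So:

target = floor + (share above floor) × spread factor × exp(−rate × mean age)

The spread factor measures the error of using the mean, since births are spread around it:

oak: clearing 5.50 h, factor 1.00, above floor 7.80 %, target 11.0 %

larch: clearing 17.2 h, factor 1.02, above floor 10.3 %, target 13.5 %

cedar: clearing 55.0 h, factor 1.26, above floor 29.3 %, target 32.5 %

Ash's clearing time is longer than the run, so births fill the whole run and the result is scaled by the share of substrate used: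

ash: share used 34.9 %, factor 1.32, above floor before scaling 34.0 %, target 0.130

Our row peaks at cedar, so it rises, then falls.

The forecast gives 12.6 %, 33.5 %, 13.8 % and 11.1 %, so rises, then falls, close to our row, though at cedar it stands 1 percentage point above us. It expects the decline at high loading, “where the target has the longest time to isomerise”.

The flask gives 12.7 %, 33.6 %, 13.8 % and 11.1 % for ash, cedar, larch and oak: rises, then falls, with the turn at 25 µM. Cedar ends the run with 2.32 % of its substrate left. Ash's clearing time of 172 h puts the substrate remaining at the end of its run at 65.1 %, and ash ends with 65.7 %.

(The constants used here belong to no real substance; no experiment stands behind them.)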